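**Assumption:** Kanzonol C has no stereocentre and is achiral, so "single enantiomer" does not apply. The only stereochemical element is the (E)-enone alkene, which is set in step 3.

## Retrosynthetic overview
1. No ring is formed. Both benzene rings are purchased as 2,4-dihydroxyacetophenone (1) and 4-hydroxybenzaldehyde (3), and all ten prenyl carbons come from 3-chloro-3-methylbut-1-yne (2).
2. The phenol para to each carbonyl is masked as a 1,1-dimethylpropargyl ether (4 and 5). This group serves as both protecting group and latent prenyl group.
3. Cα=Cβ disconnection: Claisen–Schmidt condensation of 4 and 5 gives the (E)-chalcone 6.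
4. Adjusting both alkynes to alkenes gives the bis(1,1-dimethylallyl) ether 7.
5. Both aryl–CH2 (prenyl) bonds are disconnected by one double aromatic Claisen rearrangement, 7 → 8. This also frees the two phenols, so no deprotection step is needed.

## Route

**Step 1**
Reactants: 1, 2,4-dihydroxyacetophenone; 2, 3-chloro-3-methylbut-1-yne
Product: 4, 1-[2-hydroxy-4-(2-methylbut-3-yn-2-yloxy)phenyl]ethan-1-one
Conditions: 2 (1.3 equiv), DBU (1.3 equiv), CuCl2·2H2O (1 mol %), MeCN, 0 °C → rt, N2
Reagents that add atoms: 3-chloro-3-methylbut-1-yne, C#CC(C)(C)Cl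
Why: In this Cu-catalysed propargylic O-alkylation, only the acidic, unchelated 4-OH is deprotonated and attacks the tertiary carbon of the Cu-allenylidene intermediate, the 2-OH stays hydrogen-bonded to the ketone and unreactive, and the low temperature prevents chromene formation.

**Step 2**
Reactants: 3, 4-hydroxybenzaldehyde; 2, 3-chloro-3-methylbut-1-yne
Product: 5, 4-(2-methylbut-3-yn-2-yloxy)benzaldehyde
Conditions: 2 (1.3 equiv), DBU (1.3 equiv), CuCl2·2H2O (1 mol %), MeCN, 0 °C → rt, N2
Reagents that add atoms: 3-chloro-3-methylbut-1-yne, C#CC(C)(C)Cl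
Why: This is the same Cu-catalysed propargylic etherification, which works best with acidic, electron-poor phenols and leaves the aldehyde untouched.

**Step 3**
Reactants: 4, the ketone ether; 5, the aldehyde ether
Product: 6, (E)-1-[2-hydroxy-4-(2-methylbut-3-yn-2-yloxy)phenyl]-3-[4-(2-methylbut-3-yn-2-yloxy)phenyl]prop-2-en-1-one
Conditions: KOH (50% aq, ~10 equiv), EtOH, 0 °C → rt, 24–48 h; then cold 1 M HCl to pH ~5
Reagents that add atoms: none
Why: With the deactivating para-phenols capped, this Claisen–Schmidt aldol condensation proceeds normally, E1cB loss of water gives only the thermodynamic (E)-enone, and the tertiary propargyl ethers and terminal alkynes are inert to aqueous-ethanolic KOH.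

**Step 4**
Reactants: 6, the bis(propargyl ether) chalcone
Product: 7, (E)-1-[2-hydroxy-4-(2-methylbut-3-en-2-yloxy)phenyl]-3-[4-(2-methylbut-3-en-2-yloxy)phenyl]prop-2-en-1-one
Conditions: H2 (1 atm), Lindlar catalyst (Pd/CaCO3–Pb), quinoline, EtOAc, rt; stop at 2.0 equiv H2
Reagents that add atoms: none (hydrogen only)
Why: In this Lindlar semi-hydrogenation, the terminal alkynes bind the poisoned Pd far more strongly than the conjugated disubstituted enone or the vinyl products, so both C≡C bonds stop at C=C and the (E)-enone and aryl ketone survive.

**Step 5**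
Reactants: 7, the bis(1,1-dimethylallyl ether) chalcone
Product: 8, kanzonol C, (E)-1-[2,4-dihydroxy-3-(3-methylbut-2-enyl)phenyl]-3-[4-hydroxy-3-(3-methylbut-2-enyl)phenyl]prop-2-en-1-one
Conditions: PhNEt2 (degassed, 0.1 M), 140 °C, Ar, dark, 3–5 h; cold aq KHSO4 wash, SiO2 chromatography
Reagents that add atoms: none
Why: In this double aromatic [3,3] Claisen rearrangement, each tertiary ether delivers its terminal CH2 to an ortho carbon with allyl inversion to give a linear prenyl group, the two ortho sites on ring B are equivalent, and on ring A the 2'-OH···O=C chelate favours C3' over C5' (as with 4-allyloxy-2-hydroxyacetophenone); gem-dimethyl acceleration allows a mild temperature, the amine solvent buffers acid-promoted loss of isoprene and chroman formation, and no stereocentre is created while the (E)-alkene is unaffected.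

## Compound list
1 | 2,4-dihydroxyacetophenone | CC(=O)c1ccc(O)cc1O | starting material
2 | 3-chloro-3-methylbut-1-yne | C#CC(C)(C)Cl | starting material
3 | 4-hydroxybenzaldehyde | O=Cc1ccc(O)cc1 | starting material
4 | 1-[2-hydroxy-4-(2-methylbut-3-yn-2-yloxy)phenyl]ethan-1-one | CC(=O)c1ccc(OC(C)(C)C#C)cc1O | intermediate
5 | 4-(2-methylbut-3-yn-2-yloxy)benzaldehyde | O=Cc1ccc(OC(C)(C)C#C)cc1 | intermediate
6 | (E)-2'-hydroxy-4,4'-bis(2-methylbut-3-yn-2-yloxy)chalcone (C25H24O4) | C#CC(C)(C)Oc1ccc(/C=C/C(=O)c2ccc(OC(C)(C)C#C)cc2O)cc1 | intermediate
7 | (E)-2'-hydroxy-4,4'-bis(2-methylbut-3-en-2-yloxy)chalcone (C25H28O4) | C=CC(C)(C)Oc1ccc(/C=C/C(=O)c2ccc(OC(C)(C)C=C)cc2O)cc1 | intermediate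
8 | kanzonol C, (E)-2',4,4'-trihydroxy-3,3'-diprenylchalcone (C25H28O4, isomer of 7) | CC(C)=CCc1cc(/C=C/C(=O)c2ccc(O)c(CC=C(C)C)c2O)ccc1O | target

## Summary
**Total step count:** 5
**Longest linear sequence:** 4 (1 → 4 → 6 → 7 → 8)

**Steps most likely to fail**
1. **Step 5, double Claisen.**
   - Risks: some C5' regioisomer, loss of isoprene to give free phenols, and thermal cyclisation of the 2'-hydroxychalcone to the flavanone isomer (glabrol).
   - Fallback: replace the sigmatropic step with cross-coupling at fragment level. Stille-prenylate 3-iodo-2,4-bis(MOM-oxy)acetophenone and 3-bromo-4-(MOM-oxy)benzaldehyde with tributyl(prenyl)stannane and Pd(0). Then carry out the Claisen–Schmidt condensation and remove MOM with mild acid.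
2. **Step 4, Lindlar reduction on the chalcone.**
   - Risks: over-reduction to tert-amyl ethers, enone reduction, and allylic C–O hydrogenolysis.
   - Fallback: avoid alkynes and hydrogenation altogether. Install the 1,1-dimethylallyl ethers directly on 1 and 3 by Pd(0)-catalysed (Tsuji–Trost) branched O-alkylation with tert-butyl 2-methylbut-3-en-2-yl carbonate. Condensing the two ethers then gives 7.
3. **Step 1, tertiary propargylation of resacetophenone.**
   - Risks: modest conversion, elimination of 2 to the enyne, and Glaser coupling.
   - Fallback: change the latent prenyl group. O-allylate 1 and 3 (allyl bromide, K2CO3), condense them, and run a double Claisen rearrangement to the 3,3'-diallyl chalcone. Both allyl groups are then converted to prenyl by double cross-metathesis with 2-methyl-2-butene (Grubbs II), for the same step count.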